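**Retrosynthetic overview**

1. The target is a resveratrol-type trimer: an all-trans 1,2,3-trisubstituted indane-4,6-diol whose C2 carries an enantiopure trans-2,3-diaryl-2,3-dihydrobenzofuran. The (S)-carbinol on C1 is made last from the aryl ketone, after global removal of benzyl and tert-butyl groups.
2. Key disconnection: both bonds from the benzo ring of the indane, C7a–C1 and C3a–C3, are cut at once. This gives a 3,5-dioxygenated aryne and an all-carbon 1,3-zwitterion, stored as a 2,3-dihydrofuran (temporary ring) and released by base.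
3. Enabling feature: C3 carries a 4-hydroxyphenyl group, so C3 can be the exocyclic carbon of a p-quinone methide (electrophile). C1 carries the aryl carbinol carbon, so as aryl ketone plus a removable tert-butyl ester it is a β-ketoester enolate carbon (nucleophile). O-4 of the benzo ring polarises the C3a≡C7a aryne so that the enolate enters at C7a and the aryl anion at C3a closes on C3.
4. The dihydrofuran comes from an (E)-stilbene (Horner–Wadsworth–Emmons) and a diazo β-ketoester (rhodium-carbenoid [3+2]). That step sets C2 of the indane under control of the dihydrobenzofuran, which is made by enantioselective carbene C–H insertion and acid epimerisation to trans.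
5. Ring order: dihydrobenzofuran, then dihydrofuran (temporary), then the cyclopentane ring of the indane (key step).

Key step: step 17

Assumption: 1, 4, 15, 17 and 21 are purchased; the sense of induction of Rh2(R-PTAD)4 (step 7) is assigned by analogy with simpler substrates, and the antipodal catalyst is used if it proves opposite; step 20 is written for the Me-CBS enantiomer that gives the drawn configuration.

**Route**

Step 1
Reactants: 1 1-bromo-3,5-bis(benzyloxy)benzene
Product: 2 2-bromo-4,6-bis(benzyloxy)benzaldehyde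
Conditions: POCl3, DMF, 0 → 80 °C; then H2O
Reagents that add atoms: N,N-dimethylformamide, CN(C)C=O; water, O
Why: Vilsmeier–Haack formylation should occur para to one benzyloxy group and ortho to the other at the position next to bromine, the site between the two ethers being more hindered.

Step 2
Reactants: 2 2-bromo-4,6-bis(benzyloxy)benzaldehyde
Product: 3 4-(benzyloxy)-2-bromo-6-hydroxybenzaldehyde
Conditions: MgBr2·OEt2, toluene/Et2O, 80 °C; aq. HCl
Reagents that add atoms: none
Why: Chelation of MgBr2 between the aldehyde oxygen and the ortho ether directs bromide-mediated debenzylation to that ether only (chelation-controlled ether cleavage).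

Step 3
Reactants: 3 4-(benzyloxy)-2-bromo-6-hydroxybenzaldehyde; 4 4-(benzyloxy)benzyl chloride
Product: 5 4-(benzyloxy)-2-{[4-(benzyloxy)benzyl]oxy}-6-bromobenzaldehyde
Conditions: K2CO3, DMF, 60 °C
Reagents that add atoms: none
Why: Williamson etherification installs the 4-(benzyloxy)benzyl group whose benzylic C–H becomes C2 of the dihydrobenzofuran.

Step 4
Reactants: 5 4-(benzyloxy)-2-{[4-(benzyloxy)benzyl]oxy}-6-bromobenzaldehyde; 1 1-bromo-3,5-bis(benzyloxy)benzene
Product: 7 [4-(benzyloxy)-2-{[4-(benzyloxy)benzyl]oxy}-6-bromophenyl][3,5-bis(benzyloxy)phenyl]methanol (racemic), via 3,5-bis(benzyloxy)phenylmagnesium bromide 6 (not isolated)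
Conditions: 1, Mg, THF, reflux; then 5, THF, 0 °C; aq. NH4Cl
Reagents that add atoms: none
Why: Grignard addition to the aldehyde; the carbinol centre is removed in the next step.

Step 5
Reactants: 7 the diaryl carbinol
Product: 8 [4-(benzyloxy)-2-{[4-(benzyloxy)benzyl]oxy}-6-bromophenyl][3,5-bis(benzyloxy)phenyl]methanone
Conditions: Dess–Martin periodinane, CH2Cl2, rt
Reagents that add atoms: none
Why: Dess–Martin oxidation of a diaryl carbinol to the benzophenone.

Step 6
Reactants: 8 the diaryl ketone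
Product: 9 hydrazone of 8 (E/Z mixture)
Conditions: N2H4·H2O (excess), AcOH (cat.), n-BuOH, 110 °C
Reagents that add atoms: hydrazine, NN
Why: Hydrazone condensation, forced with excess hydrazine and heat because the ketone is di-ortho-substituted.

Step 7
Reactants: 9 hydrazone of 8
Product: 11 (2S,3R)-6-(benzyloxy)-2-[4-(benzyloxy)phenyl]-3-[3,5-bis(benzyloxy)phenyl]-4-bromo-2,3-dihydro-1-benzofuran (2,3-cis), via diaryldiazomethane 10 (not isolated)
Conditions: MnO2, CH2Cl2, 0 °C, filtration; then Rh2(R-PTAD)4 (dirhodium tetrakis[(R)-(1-adamantyl)(phthalimido)acetate], 1 mol %), CH2Cl2, 0 °C → rt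
Reagents that add atoms: none
Why: Dehydrogenation gives the donor/donor diazo compound and the chiral dirhodium carboxylate effects enantioselective intramolecular 1,5 C–H insertion of the diaryl carbene into the benzylic ether C–H, which sets C3 (R) by catalyst control and C2 cis to it in the concerted insertion.

Step 8
Reactants: 11 the cis-dihydrobenzofuran
Product: 12 (2R,3R)-6-(benzyloxy)-2-[4-(benzyloxy)phenyl]-3-[3,5-bis(benzyloxy)phenyl]-4-bromo-2,3-dihydro-1-benzofuran (2,3-trans)
Conditions: TFA, CH2Cl2, rt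
Reagents that add atoms: none
Why: Acid epimerisation: reversible ionisation of the C2–O bond to the 4-alkoxybenzyl cation and reclosure should give the thermodynamically preferred trans isomer, with C3 untouched.

Step 9
Reactants: 12 the trans bromide
Product: 14 (2R,3R)-6-(benzyloxy)-2-[4-(benzyloxy)phenyl]-3-[3,5-bis(benzyloxy)phenyl]-2,3-dihydro-1-benzofuran-4-carbaldehyde, via 4-lithio dihydrobenzofuran 13 (not isolated)
Conditions: n-BuLi, THF, −78 °C; DMF, −78 → 0 °C; aq. NH4Cl
Reagents that add atoms: N,N-dimethylformamide, CN(C)C=O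
Why: Bromine–lithium exchange, faster at −78 °C than benzylic deprotonation, followed by Bouveault formylation.

Step 10
Reactants: 14 the aldehyde; 15 diethyl (3,5-di-tert-butyl-4-hydroxybenzyl)phosphonate
Product: 16 4-[(E)-2-{(2R,3R)-6-(benzyloxy)-2-[4-(benzyloxy)phenyl]-3-[3,5-bis(benzyloxy)phenyl]-2,3-dihydro-1-benzofuran-4-yl}ethenyl]-2,6-di-tert-butylphenol
Conditions: KOt-Bu (2.5 equiv), THF, 0 °C → rt; aq. NH4Cl
Reagents that add atoms: none
Why: Horner–Wadsworth–Emmons olefination of the phosphonate dianion, E-selective.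

Step 11
Reactants: 17 methyl 4-(benzyloxy)benzoate
Product: 18 tert-butyl 3-[4-(benzyloxy)phenyl]-3-oxopropanoate
Conditions: LDA (2.2 equiv), tert-butyl acetate, THF, −78 °C; then 17, −78 → 0 °C; aq. NH4Cl
Reagents that add atoms: tert-butyl acetate, CC(=O)OC(C)(C)C
Why: Crossed Claisen condensation; the tert-butyl ester is the activating group that step 18 removes.

Step 12
Reactants: 18 the β-ketoester
Product: 19 tert-butyl 3-[4-(benzyloxy)phenyl]-2-diazo-3-oxopropanoate
Conditions: 4-acetamidobenzenesulfonyl azide, Et3N, MeCN, rt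
Reagents that add atoms: 4-acetamidobenzenesulfonyl azide, CC(=O)Nc1ccc(cc1)S(=O)(=O)N=[N+]=[N-]
Why: Regitz diazo transfer to an active methylene.

Step 13
Reactants: 16 the (E)-stilbene; 19 the diazo β-ketoester
Product: 20 tert-butyl (2S,3S)-5-[4-(benzyloxy)phenyl]-2-(3,5-di-tert-butyl-4-hydroxyphenyl)-3-{(2R,3R)-6-(benzyloxy)-2-[4-(benzyloxy)phenyl]-3-[3,5-bis(benzyloxy)phenyl]-2,3-dihydro-1-benzofuran-4-yl}-2,3-dihydrofuran-4-carboxylate (2,3-trans)
Conditions: Rh2(OAc)4 (2 mol %), 19 added slowly, PhF, 60 °C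
Reagents that add atoms: none
Why: Rhodium-carbenoid formal [3+2] cycloaddition of an α-diazo-β-ketoester with an electron-rich alkene: the carbenoid carbon bonds to the stilbene carbon next to the benzofuran, the p-hydroxybenzyl cation is closed by the enolate oxygen to the trans dihydrofuran, and the new C–C bond (future C2 of the indane) should form on the face opposite the 3-aryl group of the dihydrobenzofuran in the rotamer that turns the styryl unit away from C3 (substrate control).

Step 14
Reactants: 21 3,5-bis(benzyloxy)phenol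
Product: 22 3,5-bis(benzyloxy)phenyl N-isopropylcarbamate
Conditions: i-PrNCO, Et3N (cat.), CH2Cl2, rt
Reagents that add atoms: isopropyl isocyanate, CC(C)N=C=O
Why: Carbamoylation of the phenol installs the ortho-directing group.

Step 15
Reactants: 22 the carbamate
Product: 25 3,5-bis(benzyloxy)-2-(trimethylsilyl)phenyl N-isopropylcarbamate, via N-silyl carbamate 23 (not isolated), via ortho-lithiated carbamate 24 (not isolated)
Conditions: TBSOTf, TMEDA, Et2O, 0 °C → rt; then n-BuLi, TMEDA, −78 °C; TMSCl; aq. NaHSO4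
Reagents that add atoms: chlorotrimethylsilane, C[Si](C)(C)Cl
Why: Directed ortho-metalation of the N-silylated carbamate at the position flanked by the carbamate and a benzyloxy group, then C-silylation.

Step 16
Reactants: 25 the silyl carbamate
Product: 27 3,5-bis(benzyloxy)-2-(trimethylsilyl)phenyl trifluoromethanesulfonate, via 3,5-bis(benzyloxy)-2-(trimethylsilyl)phenol 26 (not isolated)
Conditions: DBU, Et2NH, MeCN, 40 °C; then PhNTf2, rt
Reagents that add atoms: N-phenylbis(trifluoromethanesulfonimide), O=S(=O)(N(c1ccccc1)S(=O)(=O)C(F)(F)F)C(F)(F)F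
Why: Amine-mediated carbamate cleavage and triflation of the phenoxide give the ortho-silylaryl triflate aryne precursor.

Step 17
Reactants: 20 the dihydrofuran; 27 the ortho-silylaryl triflate
Product: 30 tert-butyl (2S,3S)-1-[4-(benzyloxy)benzoyl]-4,6-bis(benzyloxy)-3-(3,5-di-tert-butyl-4-hydroxyphenyl)-2-{(2R,3R)-6-(benzyloxy)-2-[4-(benzyloxy)phenyl]-3-[3,5-bis(benzyloxy)phenyl]-2,3-dihydro-1-benzofuran-4-yl}-2,3-dihydro-1H-indene-1-carboxylate (C1 epimers), via 3,5-bis(benzyloxy)benzyne 28 (not isolated), via quinone methide enolate 29 (not isolated)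
Conditions: CsF (4 equiv), 18-crown-6 (cat.), MeCN/toluene, 27 (2 equiv) by syringe pump, 50 °C; aq. NH4Cl
Reagents that add atoms: none
Why: Proposed new method: CsF deprotonates the hindered phenol of 20 and the phenoxide expels the enolate oxygen from the benzylic C2 of the dihydrofuran (retro-oxa-1,6-addition), which unmasks the all-carbon 1,3-zwitterion 29 while the same fluoride releases aryne 28; the enolate carbon adds to the aryne carbon distal to the neighbouring benzyloxy group, and the aryl anion so formed closes on the quinone methide carbon by 1,6-addition, which restores the phenol ring. The closest known reaction types are the fluoride- or base-triggered release of p-quinone methides from 4-oxybenzyl precursors with capture by 1,3-dicarbonyl nucleophiles, the C-arylation/σ-insertion of β-ketoester enolates with arynes, and aryne annulations in which a heteroatom nucleophile adds first and the aryl anion then closes by 1,6-addition onto a tethered p-quinone methide. The one ring that is closed, the cyclopentane of the indane, forms by 5-exo-trig conjugate addition of the aryl anion, the first C–C bond being intermolecular. The new stereocentre at C3 is set in this closure trans to the benzofuranyl group on C2, because the bulky quinone methide ring avoids that group in the envelope transition state; C2 is carried over from 20, and the quaternary C1 forms as a mixture that converges in step 18. The step needs aryne regioselectivity (secured by the inductive effect of the benzyloxy group next to the triple bond), C-arylation without phenoxide O-arylation (soft tertiary β-ketoester carbanion, two ortho tert-butyl groups), 5-exo capture of the quinone methide over 4-exo attack on the ketone or ester (higher electrophilicity, lower strain), and aryne capture that outruns quinone methide–styrene tautomerisation at C2; reclosure to 20 or to the isomeric donor–acceptor cyclopropane is harmless because both reopen, and the absence of acid keeps the quinone methide from seven-membered Friedel–Crafts closure with the 3,5-bis(benzyloxy)phenyl ring.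

Step 18
Reactants: 30 the indane β-ketoester
Product: 31 [(1S,2R,3S)-4,6-dihydroxy-3-(4-hydroxyphenyl)-2-{(2R,3R)-3-(3,5-dihydroxyphenyl)-6-hydroxy-2-(4-hydroxyphenyl)-2,3-dihydro-1-benzofuran-4-yl}-2,3-dihydro-1H-inden-1-yl](4-hydroxyphenyl)methanone
Conditions: AlCl3 (excess), pentamethylbenzene, toluene/MeNO2, 0 → 50 °C; aq. HCl
Reagents that add atoms: none
Why: AlCl3 does three known things in one pot, namely Lewis-acid debenzylation with pentamethylbenzene as benzyl cation trap, retro-Friedel–Crafts transfer of the two aryl tert-butyl groups to toluene, and cleavage of the tert-butyl ester with decarboxylation of the β-keto acid, after which C1 is protonated to the thermodynamically preferred epimer, trans to the C2 substituent.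

Step 19
Reactants: 31 the octaphenol ketone
Product: 32 octaacetate of 31
Conditions: Ac2O, pyridine, DMAP (cat.), CH2Cl2, 0 °C → rt
Reagents that add atoms: acetic anhydride, CC(=O)OC(C)=O
Why: Peracetylation keeps the ketone electrophilic (no phenoxide conjugation) and protects the later carbinol from ionisation.

Step 20
Reactants: 32 the octaacetate ketone
Product: 33 octaacetate of the target, (S)-carbinol
Conditions: 2-methyl-CBS-oxazaborolidine (1 equiv, one enantiomer), BH3·SMe2, THF/CH2Cl2, −20 → 0 °C; MeOH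
Reagents that add atoms: none
Why: Corey–Bakshi–Shibata reduction with the aryl ring as the large group, where the catalyst enantiomer is chosen to deliver hydride to the face that gives the (S)-carbinol, in agreement with the Felkin–Anh preference for attack anti to the C1–C7a bond.

Step 21
Reactants: 33 the octaacetate carbinol
Product: 34 (1S,2R,3S)-1-[(S)-hydroxy(4-hydroxyphenyl)methyl]-3-(4-hydroxyphenyl)-2-[(2R,3R)-3-(3,5-dihydroxyphenyl)-6-hydroxy-2-(4-hydroxyphenyl)-2,3-dihydro-1-benzofuran-4-yl]-2,3-dihydro-1H-indene-4,6-diol (CNP0175860.1)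
Conditions: NH3 (7 M in MeOH), 0 °C → rt, argon
Reagents that add atoms: none
Why: Ammonolysis of the eight aryl acetates under mild, non-acidic conditions, which the benzylic 4-hydroxyphenyl carbinol should tolerate without quinone methide formation or dehydration.

**Compound list**

1 | 1-bromo-3,5-bis(benzyloxy)benzene | Brc1cc(OCc2ccccc2)cc(OCc2ccccc2)c1 | starting material
2 | 2-bromo-4,6-bis(benzyloxy)benzaldehyde | O=Cc1c(Br)cc(OCc2ccccc2)cc1OCc1ccccc1 | intermediate
3 | 4-(benzyloxy)-2-bromo-6-hydroxybenzaldehyde | O=Cc1c(Br)cc(OCc2ccccc2)cc1O | intermediate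
4 | 4-(benzyloxy)benzyl chloride | ClCc1ccc(OCc2ccccc2)cc1 | starting material
5 | 4-(benzyloxy)-2-{[4-(benzyloxy)benzyl]oxy}-6-bromobenzaldehyde | O=Cc1c(Br)cc(OCc2ccccc2)cc1OCc1ccc(OCc2ccccc2)cc1 | intermediate
6 | 3,5-bis(benzyloxy)phenylmagnesium bromide | Br[Mg]c1cc(OCc2ccccc2)cc(OCc2ccccc2)c1 | intermediate (not isolated)
7 | [4-(benzyloxy)-2-{[4-(benzyloxy)benzyl]oxy}-6-bromophenyl][3,5-bis(benzyloxy)phenyl]methanol, racemic | OC(c1cc(OCc2ccccc2)cc(OCc2ccccc2)c1)c1c(Br)cc(OCc2ccccc2)cc1OCc1ccc(OCc2ccccc2)cc1 | intermediate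
8 | [4-(benzyloxy)-2-{[4-(benzyloxy)benzyl]oxy}-6-bromophenyl][3,5-bis(benzyloxy)phenyl]methanone | O=C(c1cc(OCc2ccccc2)cc(OCc2ccccc2)c1)c1c(Br)cc(OCc2ccccc2)cc1OCc1ccc(OCc2ccccc2)cc1 | intermediate
9 | hydrazone of 8 (E/Z) | NN=C(c1cc(OCc2ccccc2)cc(OCc2ccccc2)c1)c1c(Br)cc(OCc2ccccc2)cc1OCc1ccc(OCc2ccccc2)cc1 | intermediate
10 | 1-{[3,5-bis(benzyloxy)phenyl](diazo)methyl}-4-(benzyloxy)-2-{[4-(benzyloxy)benzyl]oxy}-6-bromobenzene | [N-]=[N+]=C(c1cc(OCc2ccccc2)cc(OCc2ccccc2)c1)c1c(Br)cc(OCc2ccccc2)cc1OCc1ccc(OCc2ccccc2)cc1 | intermediate (not isolated)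
11 | (2S,3R)-6-(benzyloxy)-2-[4-(benzyloxy)phenyl]-3-[3,5-bis(benzyloxy)phenyl]-4-bromo-2,3-dihydro-1-benzofuran (cis) | Brc1cc(OCc2ccccc2)cc2c1[C@@H](c1cc(OCc3ccccc3)cc(OCc3ccccc3)c1)[C@@H](c1ccc(OCc3ccccc3)cc1)O2 | intermediate
12 | (2R,3R)-6-(benzyloxy)-2-[4-(benzyloxy)phenyl]-3-[3,5-bis(benzyloxy)phenyl]-4-bromo-2,3-dihydro-1-benzofuran (trans) | Brc1cc(OCc2ccccc2)cc2c1[C@@H](c1cc(OCc3ccccc3)cc(OCc3ccccc3)c1)[C@H](c1ccc(OCc3ccccc3)cc1)O2 | intermediate
13 | 4-lithio derivative of 12 (lithium in place of bromine) | [Li]c1cc(OCc2ccccc2)cc2c1[C@@H](c1cc(OCc3ccccc3)cc(OCc3ccccc3)c1)[C@H](c1ccc(OCc3ccccc3)cc1)O2 | intermediate (not isolated)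
14 | (2R,3R)-6-(benzyloxy)-2-[4-(benzyloxy)phenyl]-3-[3,5-bis(benzyloxy)phenyl]-2,3-dihydro-1-benzofuran-4-carbaldehyde | O=Cc1cc(OCc2ccccc2)cc2c1[C@@H](c1cc(OCc3ccccc3)cc(OCc3ccccc3)c1)[C@H](c1ccc(OCc3ccccc3)cc1)O2 | intermediate
15 | diethyl (3,5-di-tert-butyl-4-hydroxybenzyl)phosphonate | CCOP(=O)(Cc1cc(C(C)(C)C)c(O)c(C(C)(C)C)c1)OCC | starting material
16 | 4-[(E)-2-{(2R,3R)-6-(benzyloxy)-2-[4-(benzyloxy)phenyl]-3-[3,5-bis(benzyloxy)phenyl]-2,3-dihydro-1-benzofuran-4-yl}ethenyl]-2,6-di-tert-butylphenol | CC(C)(C)c1cc(/C=C/c2cc(OCc3ccccc3)cc3c2[C@@H](c2cc(OCc4ccccc4)cc(OCc4ccccc4)c2)[C@H](c2ccc(OCc4ccccc4)cc2)O3)cc(C(C)(C)C)c1O | intermediate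
17 | methyl 4-(benzyloxy)benzoate | COC(=O)c1ccc(OCc2ccccc2)cc1 | starting material
18 | tert-butyl 3-[4-(benzyloxy)phenyl]-3-oxopropanoate | CC(C)(C)OC(=O)CC(=O)c1ccc(OCc2ccccc2)cc1 | intermediate
19 | tert-butyl 3-[4-(benzyloxy)phenyl]-2-diazo-3-oxopropanoate | CC(C)(C)OC(=O)C(=[N+]=[N-])C(=O)c1ccc(OCc2ccccc2)cc1 | intermediate
20 | tert-butyl (2S,3S)-5-[4-(benzyloxy)phenyl]-2-(3,5-di-tert-butyl-4-hydroxyphenyl)-3-[(2R,3R)-dihydrobenzofuran-4-yl unit of 12]-2,3-dihydrofuran-4-carboxylate (2,3-trans) | CC(C)(C)OC(=O)C1=C(c2ccc(OCc3ccccc3)cc2)O[C@H](c2cc(C(C)(C)C)c(O)c(C(C)(C)C)c2)[C@H]1c1cc(OCc2ccccc2)cc2c1[C@@H](c1cc(OCc3ccccc3)cc(OCc3ccccc3)c1)[C@H](c1ccc(OCc3ccccc3)cc1)O2 | intermediate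
21 | 3,5-bis(benzyloxy)phenol | Oc1cc(OCc2ccccc2)cc(OCc2ccccc2)c1 | starting material
22 | 3,5-bis(benzyloxy)phenyl N-isopropylcarbamate | CC(C)NC(=O)Oc1cc(OCc2ccccc2)cc(OCc2ccccc2)c1 | intermediate
23 | 3,5-bis(benzyloxy)phenyl N-(tert-butyldimethylsilyl)-N-isopropylcarbamate | CC(C)N(C(=O)Oc1cc(OCc2ccccc2)cc(OCc2ccccc2)c1)[Si](C)(C)C(C)(C)C | intermediate (not isolated)
24 | 2-lithio derivative of 23 | CC(C)N(C(=O)Oc1cc(OCc2ccccc2)cc(OCc2ccccc2)c1[Li])[Si](C)(C)C(C)(C)C | intermediate (not isolated)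
25 | 3,5-bis(benzyloxy)-2-(trimethylsilyl)phenyl N-isopropylcarbamate | CC(C)NC(=O)Oc1cc(OCc2ccccc2)cc(OCc2ccccc2)c1[Si](C)(C)C | intermediate
26 | 3,5-bis(benzyloxy)-2-(trimethylsilyl)phenol | Oc1cc(OCc2ccccc2)cc(OCc2ccccc2)c1[Si](C)(C)C | intermediate (not isolated)
27 | 3,5-bis(benzyloxy)-2-(trimethylsilyl)phenyl trifluoromethanesulfonate | C[Si](C)(C)c1c(OS(=O)(=O)C(F)(F)F)cc(OCc2ccccc2)cc1OCc1ccccc1 | intermediate
28 | 3,5-bis(benzyloxy)benzyne (1,2-didehydro-3,5-bis(benzyloxy)benzene) | O(Cc1ccccc1)C1=CC(OCc2ccccc2)=CC#C1 | intermediate (not isolated)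
29 | cesium enolate of the ring-opened p-quinone methide β-ketoester (stereocentre of the future indane C2 as in 20) | [Cs+].CC(C)(C)OC(=O)C(=C([O-])c1ccc(OCc2ccccc2)cc1)[C@@H](C=C1C=C(C(C)(C)C)C(=O)C(C(C)(C)C)=C1)c1cc(OCc2ccccc2)cc2c1[C@@H](c1cc(OCc3ccccc3)cc(OCc3ccccc3)c1)[C@H](c1ccc(OCc3ccccc3)cc1)O2 | intermediate (not isolated)
30 | tert-butyl (2S,3S)-1-[4-(benzyloxy)benzoyl]-4,6-bis(benzyloxy)-3-(3,5-di-tert-butyl-4-hydroxyphenyl)-2-[(2R,3R)-dihydrobenzofuran-4-yl unit of 12]-2,3-dihydro-1H-indene-1-carboxylate (2,3-trans, C1 epimers) | CC(C)(C)c1cc(cc(C(C)(C)C)c1O)[C@H]1c2c(OCc3ccccc3)cc(OCc3ccccc3)cc2C(C(=O)OC(C)(C)C)(C(=O)c2ccc(OCc3ccccc3)cc2)[C@@H]1c1cc(OCc2ccccc2)cc2c1[C@@H](c1cc(OCc3ccccc3)cc(OCc3ccccc3)c1)[C@H](c1ccc(OCc3ccccc3)cc1)O2 | intermediate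
31 | [(1S,2R,3S)-4,6-dihydroxy-3-(4-hydroxyphenyl)-2-{(2R,3R)-3-(3,5-dihydroxyphenyl)-6-hydroxy-2-(4-hydroxyphenyl)-2,3-dihydro-1-benzofuran-4-yl}-2,3-dihydro-1H-inden-1-yl](4-hydroxyphenyl)methanone | Oc1ccc([C@H]2c3c(O)cc(O)cc3[C@@H](C(=O)c3ccc(O)cc3)[C@@H]2c2cc(O)cc3c2[C@@H](c2cc(O)cc(O)c2)[C@H](c2ccc(O)cc2)O3)cc1 | intermediate
32 | octaacetate of 31 (all eight phenols acetylated) | CC(=O)Oc1ccc([C@H]2c3c(OC(C)=O)cc(OC(C)=O)cc3[C@@H](C(=O)c3ccc(OC(C)=O)cc3)[C@@H]2c2cc(OC(C)=O)cc3c2[C@@H](c2cc(OC(C)=O)cc(OC(C)=O)c2)[C@H](c2ccc(OC(C)=O)cc2)O3)cc1 | intermediate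
33 | octaacetate of the target, free (S)-carbinol | CC(=O)Oc1ccc([C@H]2c3c(OC(C)=O)cc(OC(C)=O)cc3[C@@H]([C@H](O)c3ccc(OC(C)=O)cc3)[C@@H]2c2cc(OC(C)=O)cc3c2[C@@H](c2cc(OC(C)=O)cc(OC(C)=O)c2)[C@H](c2ccc(OC(C)=O)cc2)O3)cc1 | intermediate
34 | (1S,2R,3S)-1-[(S)-hydroxy(4-hydroxyphenyl)methyl]-3-(4-hydroxyphenyl)-2-[(2R,3R)-3-(3,5-dihydroxyphenyl)-6-hydroxy-2-(4-hydroxyphenyl)-2,3-dihydro-1-benzofuran-4-yl]-2,3-dihydro-1H-indene-4,6-diol | Oc1ccc([C@H]2c3c(O)cc(O)cc3[C@@H]([C@H](O)c3ccc(O)cc3)[C@@H]2c2cc(O)cc3c2[C@@H](c2cc(O)cc(O)c2)[C@H](c2ccc(O)cc2)O3)cc1 | target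

**Step count and risks**

Total step count: 21. Longest linear sequence: 16 steps (1–10, 13, 17–21).

Steps most likely to fail:

1. Step 17 (proposed new method). The hindered tertiary enolate may be captured by the aryne too slowly, so that phenoxide O-arylation, 4-exo acyl transfer to the aryl anion, or quinone methide–styrene tautomerisation (erosion of the C2 configuration) take over. The fallback makes the two bonds one after the other with known organometallic chemistry and no acid; it sets out from 20 and 1 and returns at 30. Compound 1 is iodinated next to bromine (N-iodosuccinimide, cat. TFA, MeCN) to 1-bromo-2-iodo-3,5-bis(benzyloxy)benzene F1. Iodine–magnesium exchange (i-PrMgCl·LiCl, THF, −40 °C) gives [2-bromo-4,6-bis(benzyloxy)phenyl]magnesium chloride F2, kept cold so that it does not eliminate to the aryne. Compound 20 is deprotonated with one equivalent of i-PrMgCl, which opens it to the magnesium enolate/quinone methide, and F2 adds 1,6 to the quinone methide carbon (known addition of aryl Grignard reagents to p-quinone methides) to give the open-chain aryl bromide F3 after aq. NH4Cl. Intramolecular palladium-catalysed α-arylation of the β-ketoester (Pd(OAc)2, P(t-Bu)3, K3PO4, toluene, 90 °C) then closes the five-membered ring to 30; epimers at the diarylmethine carbon would be separated there.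

2. Step 18. One Lewis acid has to do seven debenzylations, two retro-Friedel–Crafts dealkylations and an ester cleavage; C-benzylation of the resorcinol rings, incomplete tert-butyl transfer or Lewis-acid opening of the dihydrobenzofuran may result. The fallback separates the tasks by mechanism; it sets out from 30 and returns at 31. Hydrogenolysis (H2, Pd(OH)2 on carbon, EtOAc/MeOH) removes the seven benzyl groups as toluene and should give the heptaphenol β-ketoester F4, whose ketone is hindered and non-enolisable. AlCl3 in toluene/MeNO2 then only has to transfer the tert-butyl groups and cleave the ester with decarboxylation to give 31.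

3. Step 20. Hydride delivery to a hindered α-branched aryl ketone may show poor facial selectivity, because the branched indanyl group can compete with the aryl ring as the large group. The fallback corrects the carbinol centre by substitution instead of by reduction; it sets out from 32 and returns at 34. Compound 32 is reduced with whichever reagent gives the cleanest single epimer. If this is the (R)-carbinol octaacetate F5, Mitsunobu inversion (4-nitrobenzoic acid, PPh3, DIAD, THF) should give the (S)-4-nitrobenzoate octaacetate F6, and K2CO3 in MeOH at 0 °C removes all nine ester groups to give 34. From a mixture the unwanted epimer would be separated and returned to 32 by Dess–Martin oxidation.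

**Further compounds**

F1 | step 17 | 1-bromo-2-iodo-3,5-bis(benzyloxy)benzene | Brc1cc(OCc2ccccc2)cc(OCc2ccccc2)c1I
F2 | step 17 | [2-bromo-4,6-bis(benzyloxy)phenyl]magnesium chloride | Cl[Mg]c1c(Br)cc(OCc2ccccc2)cc1OCc1ccccc1
F3 | step 17 | tert-butyl 2-[4-(benzyloxy)benzoyl]-4-[2-bromo-4,6-bis(benzyloxy)phenyl]-4-(3,5-di-tert-butyl-4-hydroxyphenyl)-3-[(2R,3R)-dihydrobenzofuran-4-yl unit of 12]butanoate (C3 as required, C2 and C4 epimers) | CC(C)(C)OC(=O)C(C(=O)c1ccc(OCc2ccccc2)cc1)[C@H](c1cc(OCc2ccccc2)cc2c1[C@@H](c1cc(OCc3ccccc3)cc(OCc3ccccc3)c1)[C@H](c1ccc(OCc3ccccc3)cc1)O2)C(c1cc(C(C)(C)C)c(O)c(C(C)(C)C)c1)c1c(Br)cc(OCc2ccccc2)cc1OCc1ccccc1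
F4 | step 18 | heptaphenol of 30 (all seven benzyl groups removed; tert-butyl ester and aryl tert-butyl groups kept) | CC(C)(C)c1cc(cc(C(C)(C)C)c1O)[C@H]1c2c(O)cc(O)cc2C(C(=O)OC(C)(C)C)(C(=O)c2ccc(O)cc2)[C@@H]1c1cc(O)cc2c1[C@@H](c1cc(O)cc(O)c1)[C@H](c1ccc(O)cc1)O2
F5 | step 20 | octaacetate of the C-carbinol epimer of the target, (R)-carbinol | CC(=O)Oc1ccc([C@H]2c3c(OC(C)=O)cc(OC(C)=O)cc3[C@@H]([C@@H](O)c3ccc(OC(C)=O)cc3)[C@@H]2c2cc(OC(C)=O)cc3c2[C@@H](c2cc(OC(C)=O)cc(OC(C)=O)c2)[C@H](c2ccc(OC(C)=O)cc2)O3)cc1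
F6 | step 20 | (S)-4-nitrobenzoate of 33 | CC(=O)Oc1ccc([C@H]2c3c(OC(C)=O)cc(OC(C)=O)cc3[C@@H]([C@H](OC(=O)c3ccc(cc3)[N+]([O-])=O)c3ccc(OC(C)=O)cc3)[C@@H]2c2cc(OC(C)=O)cc3c2[C@@H](c2cc(OC(C)=O)cc(OC(C)=O)c2)[C@H](c2ccc(OC(C)=O)cc2)O3)cc1
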